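**Retrosynthetic overview** (carotenoid locants: ring C1 = CMe2, C2 = CH carrying the C5 arm C1''–C4'', C5 = CMe, C6 = ring carbon carrying the polyene)

1. The C50 skeleton is cut into C20 + C10 + C20: a two-fold Wittig reaction of phosphonium salt 19 with C10-dialdehyde 20, then reduction of the two side-chain esters to the allylic alcohols.
2. Salt 19 comes from enol triflate 15 by a Stille coupling that forms C6–C7; the triflate stands for a ketone at C6, and the arm on C2 is finished by a Wittig reaction on an aldehyde at C2''.
3. The cyclohexane ring (the only ring-forming event, used for both end groups) is closed at C1–C2 by a copper hydride-catalysed enantioselective reductive Michael cyclisation of the acyclic, achiral enone–enoate 6.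
4. Enabling feature: the quaternary gem-dimethyl carbon C1 lies between C6 (sp2 in the target, carried as C=O) and C2, whose arm begins CH2–CH= (a latent CH2–C=O). O=C6–C1–C2–C1''–C2''=O is therefore a 1,5-dicarbonyl, and one C1 methyl is a reduced =CH2, so hydride addition to an isopropenyl ketone makes the C1 enolate regiospecifically.
5. Compound 6 is assembled from hex-5-enoic acid, methyl acrylate and isopropenylmagnesium bromide.

Key step: step 3

Remark on the chemistry: the sense of induction of the copper–bisphosphine catalyst in step 3 cannot be assigned in advance. The ligand antipode that leads to (R)-9 is to be identified in the first runs (both are commercial).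

**Step 1**
Reactants: 1 hex-5-enoic acid; 2 methyl acrylate
Product: 3 (5E)-7-methoxy-7-oxohept-5-enoic acid
Conditions: 2 (3 equiv), Hoveyda–Grubbs II catalyst (2 mol %), CH2Cl2, 40 °C
Reagents that add atoms: none
Why: Olefin cross-metathesis of a terminal alkene with an acrylate is reliably E-selective and tolerates the free acid, and it is placed before the isopropenyl ketone exists because that group would otherwise close to a cyclohexenone by ring-closing metathesis.

**Step 2**
Reactants: 3 (5E)-7-methoxy-7-oxohept-5-enoic acid; 4 isopropenylmagnesium bromide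
Product: 6 methyl (2E)-8-methyl-7-oxonona-2,8-dienoate, via acid chloride 5 (not isolated)
Conditions: (COCl)2, cat. DMF, CH2Cl2, 0 °C to rt, evaporate; then isopropenylzinc chloride (from 4 and ZnCl2, THF, 0 °C), Pd(PPh3)4 (3 mol %), THF, 0 °C to rt
Reagents that add atoms: none
Why: In this Negishi acylation the alkenylzinc reagent made in the flask should couple with the acid chloride under Pd(0) without adding to the enoate or to the ketone that forms.

**Step 3**
Reactants: 6 methyl (2E)-8-methyl-7-oxonona-2,8-dienoate
Product: 9 methyl 2-[(1R)-2,2-dimethyl-3-oxocyclohexyl]acetate, via copper enolate 7 (not isolated), via silyl ketene acetal 8 (not isolated)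
Conditions: Cu(OAc)2·H2O (5 mol %), DTBM-SEGPHOS (5.5 mol %, its enantiomer chosen for (R)-9), (EtO)2MeSiH (1.5 equiv), toluene, 0 °C, 6 added slowly (final 0.02 M); then 1 M aq HCl/THF
Reagents that add atoms: none
Why: Proposed new method: the ligated copper hydride should deliver hydride to the unsubstituted terminal CH2 of the isopropenyl ketone, which turns that carbon into the second geminal methyl group and gives the fully substituted copper enolate 7 at C1 regiospecifically; 7 then adds to the β-carbon (C2) of the tethered (E)-enoate, the copper ester enolate so formed is silylated by the silane to 8 with return of copper hydride, and work-up hydrolyses 8 to 9. The closest known reaction type is the copper hydride-catalysed enantioselective reductive Michael (and reductive aldol) cyclisation of substrates with two tethered α,β-unsaturated carbonyl groups; new here are the enolendo mode and a tetrasubstituted enolate that closes onto a quaternary carbon. The ring closes as a 6-(enolendo)-exo-trig cyclisation through a chair-like transition state, and because the hydride step defines the enolate, no enolate towards C5 (which could only give a four-membered ring) is formed. The new stereocentre C2 is created in the C–C bond-forming step from an achiral substrate, so it is controlled only by the chiral bisphosphine on copper, which should distinguish the enantiotopic faces of the (E)-enoate held pseudo-equatorially in the chair-like array. The step needs hydride delivery to the enone and not the enoate (secured by the unsubstituted β-position and the more electrophilic ketone), cyclisation faster than intermolecular Michael addition or O-silylation of 7 (secured by slow addition, high dilution and absence of a proton source), and enantioface selectivity (secured by the ligand, to be optimised).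

**Step 4**
Reactants: 9 methyl 2-[(1R)-2,2-dimethyl-3-oxocyclohexyl]acetate
Product: 11 methyl 2-[(1R)-2,2,4-trimethyl-3-oxocyclohexyl]acetate (both C-4 epimers), via lithium enolate 10 (not isolated)
Conditions: LiHMDS (1.05 equiv), THF, −78 °C; MeI (1.5 equiv), DMPU, −78 to −20 °C
Reagents that add atoms: iodomethane, CI
Why: In this enolate alkylation the ketone α-CH2 (C5) is the only enolisable ketone position (C1 is quaternary) and is more acidic than the ester α-CH2, so one equivalent of base should give enolate 10 and methylation at C5, whose configuration is irrelevant because C5 becomes sp2 in step 5, while C2 carries no acidic hydrogen.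

**Step 5**
Reactants: 11 methyl 2-[(1R)-2,2,4-trimethyl-3-oxocyclohexyl]acetate (both C-4 epimers)
Product: 12 methyl 2-[(1R)-2,2,4-trimethyl-3-(trifluoromethanesulfonyloxy)cyclohex-3-en-1-yl]acetate
Conditions: Tf2O (1.3 equiv), 2,6-di-tert-butyl-4-methylpyridine (1.5 equiv), CH2Cl2, 0 °C to rt
Reagents that add atoms: trifluoromethanesulfonic anhydride, O=S(=O)(OS(=O)(=O)C(F)(F)F)C(F)(F)F
Why: Enol triflate formation by O-triflation with a hindered pyridine base needs no strong base, so the ester α-protons are left alone, and the double bond can only form towards C5 because C1 is quaternary, which fixes the tetrasubstituted C5=C6 alkene of the β-ring and merges both epimers of 11.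

**Step 6**
Reactants: 12 methyl 2-[(1R)-2,2,4-trimethyl-3-(trifluoromethanesulfonyloxy)cyclohex-3-en-1-yl]acetate
Product: 13 2-[(1R)-2,2,4-trimethyl-3-(trifluoromethanesulfonyloxy)cyclohex-3-en-1-yl]acetaldehyde
Conditions: DIBAL-H (1.1 equiv), CH2Cl2, −78 °C; MeOH, then aq Rochelle salt
Reagents that add atoms: none
Why: Partial reduction of a methyl ester by DIBAL-H at −78 °C stops at the aluminium hemiacetal, which releases the aldehyde on work-up, and the vinyl triflate is inert to the reagent at this temperature.

**Step 7**
Reactants: 13 2-[(1R)-2,2,4-trimethyl-3-(trifluoromethanesulfonyloxy)cyclohex-3-en-1-yl]acetaldehyde; 14 methyl 2-(triphenylphosphoranylidene)propanoate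
Product: 15 methyl (2E)-2-methyl-4-[(1R)-2,2,4-trimethyl-3-(trifluoromethanesulfonyloxy)cyclohex-3-en-1-yl]but-2-enoate
Conditions: 14 (1.3 equiv), CH2Cl2, rt to 40 °C
Reagents that add atoms: none
Why: Wittig olefination with an α-branched stabilised ylide is strongly E-selective for the trisubstituted enoate, which places the future CH2OH carbon trans to the chain as the target requires, and the ylide is too weakly basic to affect the triflate or C2.

**Step 8**
Reactants: 16 (2E)-3-methylpent-2-en-4-yn-1-ol
Product: 17 (2E,4E)-3-methyl-5-(tributylstannyl)penta-2,4-dien-1-ol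
Conditions: Bu3SnH (1.1 equiv), PdCl2(PPh3)2 (2 mol %), THF, 0 °C
Reagents that add atoms: tributyltin hydride, CCCC[SnH](CCCC)CCCC
Why: Palladium-catalysed hydrostannation of the terminal alkyne is a syn addition that places tin mainly on the terminal carbon and so gives the (4E)-dienylstannane, the internal regioisomer being removed by chromatography.

**Step 9**
Reactants: 15 methyl (2E)-2-methyl-4-[(1R)-2,2,4-trimethyl-3-(trifluoromethanesulfonyloxy)cyclohex-3-en-1-yl]but-2-enoate; 17 (2E,4E)-3-methyl-5-(tributylstannyl)penta-2,4-dien-1-ol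
Product: 18 methyl (2E)-4-[(1R)-3-[(1E,3E)-5-hydroxy-3-methylpenta-1,3-dien-1-yl]-2,2,4-trimethylcyclohex-3-en-1-yl]-2-methylbut-2-enoate
Conditions: Pd2(dba)3 (2.5 mol %), AsPh3 (20 mol %), NMP, 60 °C, dark; aq KF work-up
Reagents that add atoms: none
Why: Stille coupling of a vinyl triflate with an alkenylstannane forms C6–C7 with retention of both alkene geometries, the weakly ligated Pd/AsPh3 system in NMP is the one suited to hindered 2,6,6-trimethylcyclohexenyl triflates, and the free alcohol and the enoate are tolerated.

**Step 10**
Reactants: 18 methyl (2E)-4-[(1R)-3-[(1E,3E)-5-hydroxy-3-methylpenta-1,3-dien-1-yl]-2,2,4-trimethylcyclohex-3-en-1-yl]-2-methylbut-2-enoate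
Product: 19 {(2E,4E)-5-[(5R)-5-[(2E)-4-methoxy-3-methyl-4-oxobut-2-en-1-yl]-2,6,6-trimethylcyclohex-1-en-1-yl]-3-methylpenta-2,4-dien-1-yl}triphenylphosphonium bromide
Conditions: PPh3·HBr (1.05 equiv), MeOH, rt, dark
Reagents that add atoms: triphenylphosphine hydrobromide, [Br-].c1ccccc1[PH+](c1ccccc1)c1ccccc1
Why: Conversion of the dienylic alcohol into the phosphonium salt runs through the pentadienyl cation, which PPh3 captures at the primary terminus, the standard entry to C15-type Wittig salts, and the enoate and C2 are inert to the weakly acidic medium.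

**Step 11**
Reactants: 19 the phosphonium bromide of step 10 (two equivalents); 20 (2E,4E,6E)-2,7-dimethylocta-2,4,6-trienedial
Product: 23 dimethyl (2E,2'E)-4,4'-[(2R,2'R)-β,β-carotene-2,2'-diyl]bis(2-methylbut-2-enoate), via phosphorus ylide 21 (not isolated), via mono-olefinated aldehyde 22 (not isolated)
Conditions: 19 (2.2 equiv), NaOMe (2.4 equiv), MeOH/CH2Cl2, 0 °C to rt; then heptane, reflux, dark, crystallisation
Reagents that add atoms: none
Why: The two-fold Wittig olefination of the symmetrical dialdehyde forms C11=C12 and C11'=C12', Z isomers at these disubstituted bonds should be converted into the all-E polyene by thermal equilibration as is usual for carotenoids, and methoxide in methanol cannot alter the methyl esters.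

**Step 12**
Reactants: 23 dimethyl (2E,2'E)-4,4'-[(2R,2'R)-β,β-carotene-2,2'-diyl]bis(2-methylbut-2-enoate)
Product: 24 (2R,2'R)-2,2'-bis[(2E)-4-hydroxy-3-methylbut-2-en-1-yl]-β,β-carotene (the target)
Conditions: DIBAL-H (5 equiv), CH2Cl2/toluene, −78 to −30 °C, argon, dark; aq Rochelle salt
Reagents that add atoms: none
Why: DIBAL-H reduces the two α,β-unsaturated methyl esters by 1,2-addition to the primary allylic alcohols without touching the polyene, the enoate geometry or the stereocentres C2 and C2', which are not next to any acidifying group.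

**Compound list**

1 | hex-5-enoic acid | C=CCCCC(=O)O | starting material
2 | methyl acrylate | C=CC(=O)OC | starting material
3 | (5E)-7-methoxy-7-oxohept-5-enoic acid | OC(=O)CCC/C=C/C(=O)OC | intermediate
4 | isopropenylmagnesium bromide | C=C(C)[Mg]Br | starting material
5 | methyl (2E)-7-chloro-7-oxohept-2-enoate (acid chloride) | ClC(=O)CCC/C=C/C(=O)OC | intermediate
6 | methyl (2E)-8-methyl-7-oxonona-2,8-dienoate | C=C(C)C(=O)CCC/C=C/C(=O)OC | intermediate
7 | copper(I) enolate of methyl (2E)-8-methyl-7-oxonon-2-enoate (bisphosphine on copper not drawn) | CC(C)=C(O[Cu])CCC/C=C/C(=O)OC | intermediate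
8 | diethoxy(methyl)silyl methyl ketene acetal of 9 | COC(O[Si](C)(OCC)OCC)=C[C@H]1CCCC(=O)C1(C)C | intermediate
9 | methyl 2-[(1R)-2,2-dimethyl-3-oxocyclohexyl]acetate | O=C1CCC[C@H](CC(=O)OC)C1(C)C | intermediate
10 | lithium enolate of 9 (enolised towards the ring CH2) | [Li]OC1=CCC[C@H](CC(=O)OC)C1(C)C | intermediate
11 | methyl 2-[(1R)-2,2,4-trimethyl-3-oxocyclohexyl]acetate (both C-4 epimers) | O=C1C(C)CC[C@H](CC(=O)OC)C1(C)C | intermediate
12 | methyl 2-[(1R)-2,2,4-trimethyl-3-(trifluoromethanesulfonyloxy)cyclohex-3-en-1-yl]acetate | FC(F)(F)S(=O)(=O)OC1=C(C)CC[C@H](CC(=O)OC)C1(C)C | intermediate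
13 | 2-[(1R)-2,2,4-trimethyl-3-(trifluoromethanesulfonyloxy)cyclohex-3-en-1-yl]acetaldehyde | FC(F)(F)S(=O)(=O)OC1=C(C)CC[C@H](CC=O)C1(C)C | intermediate
14 | methyl 2-(triphenylphosphoranylidene)propanoate | COC(=O)C(C)=P(c1ccccc1)(c1ccccc1)c1ccccc1 | starting material
15 | methyl (2E)-2-methyl-4-[(1R)-2,2,4-trimethyl-3-(trifluoromethanesulfonyloxy)cyclohex-3-en-1-yl]but-2-enoate | FC(F)(F)S(=O)(=O)OC1=C(C)CC[C@H](C/C=C(\C)C(=O)OC)C1(C)C | intermediate
16 | (2E)-3-methylpent-2-en-4-yn-1-ol | OC/C=C(\C)C#C | starting material
17 | (2E,4E)-3-methyl-5-(tributylstannyl)penta-2,4-dien-1-ol | OC/C=C(C)/C=C/[Sn](CCCC)(CCCC)CCCC | intermediate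
18 | methyl (2E)-4-[(1R)-3-[(1E,3E)-5-hydroxy-3-methylpenta-1,3-dien-1-yl]-2,2,4-trimethylcyclohex-3-en-1-yl]-2-methylbut-2-enoate | OC/C=C(C)/C=C/C1=C(C)CC[C@H](C/C=C(\C)C(=O)OC)C1(C)C | intermediate
19 | {(2E,4E)-5-[(5R)-5-[(2E)-4-methoxy-3-methyl-4-oxobut-2-en-1-yl]-2,6,6-trimethylcyclohex-1-en-1-yl]-3-methylpenta-2,4-dien-1-yl}triphenylphosphonium bromide | [Br-].c1ccccc1[P+](c1ccccc1)(c1ccccc1)C/C=C(C)/C=C/C1=C(C)CC[C@H](C/C=C(\C)C(=O)OC)C1(C)C | intermediate
20 | (2E,4E,6E)-2,7-dimethylocta-2,4,6-trienedial | O=C/C(C)=C/C=C/C=C(C)/C=O | starting material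
21 | phosphorus ylide from 19 | c1ccccc1P(c1ccccc1)(c1ccccc1)=C/C=C(C)/C=C/C1=C(C)CC[C@H](C/C=C(\C)C(=O)OC)C1(C)C | intermediate
22 | mono-olefinated aldehyde: methyl (2E)-4-[(1R)-3-[(1E,3E,5E,7E,9E,11E)-3,7,12-trimethyl-13-oxotrideca-1,3,5,7,9,11-hexaen-1-yl]-2,2,4-trimethylcyclohex-3-en-1-yl]-2-methylbut-2-enoate | O=C/C(C)=C/C=C/C=C(C)/C=C/C=C(C)/C=C/C1=C(C)CC[C@H](C/C=C(\C)C(=O)OC)C1(C)C | intermediate
23 | dimethyl (2E,2'E)-4,4'-[(2R,2'R)-β,β-carotene-2,2'-diyl]bis(2-methylbut-2-enoate) | CC1=C(/C=C/C(C)=C/C=C/C(C)=C/C=C/C=C(C)/C=C/C=C(C)/C=C/C2=C(C)CC[C@H](C/C=C(\C)C(=O)OC)C2(C)C)C(C)(C)[C@@H](C/C=C(\C)C(=O)OC)CC1 | intermediate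
24 | (2R,2'R)-2,2'-bis[(2E)-4-hydroxy-3-methylbut-2-en-1-yl]-β,β-carotene | CC1=C(/C=C/C(C)=C/C=C/C(C)=C/C=C/C=C(C)/C=C/C=C(C)/C=C/C2=C(C)CC[C@H](C/C=C(\C)CO)C2(C)C)C(C)(C)[C@@H](C/C=C(\C)CO)CC1 | target

**Total step count:** 12
**Longest linear sequence:** 11 steps (steps 1–7 and 9–12; step 8 is a one-step side branch)

**Steps most likely to fail**

Step 3 (proposed new method). The copper enolate may be silylated or may add to the enone of a second substrate molecule before it cyclises, and the two faces of the enoate may be poorly differentiated, so that conversion to the ring or the enantiomeric purity at C2 is insufficient. The fallback sets out from 6 and uses known chemistry only. A protonative conjugate reduction with catalytic triphenylphosphine copper hydride, silane and tert-butanol in toluene reduces only the isopropenyl ketone and should give methyl (2E)-8-methyl-7-oxonon-2-enoate F1. Catalytic NaOMe in MeOH then effects a thermodynamic intramolecular Michael addition; only the enolate on the isopropyl side can close a six-membered ring. This should give racemic methyl 2-(2,2-dimethyl-3-oxocyclohexyl)acetate F2, which is resolved by preparative chromatography on a chiral stationary phase (SFC). The route is rejoined at 9.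

Step 9. Oxidative addition and transmetalation at the tetrasubstituted triflate next to the quaternary carbon may be slow, so that protodestannylation and homocoupling of the stannane take over. The fallback sets out from 15 and the commercial enynol 16. A Sonogashira coupling (Pd(PPh3)4, CuI, i-Pr2NH, DMF), which is far less sensitive to hindrance, should give methyl (2E)-4-[(1R)-3-[(3E)-5-hydroxy-3-methylpent-3-en-1-yn-1-yl]-2,2,4-trimethylcyclohex-3-en-1-yl]-2-methylbut-2-enoate F3. Semi-reduction of the conjugated alkyne with activated zinc (Zn/Cu/Ag, MeOH/H2O) should give methyl (2E)-4-[(1R)-3-[(1Z,3E)-5-hydroxy-3-methylpenta-1,3-dien-1-yl]-2,2,4-trimethylcyclohex-3-en-1-yl]-2-methylbut-2-enoate F4. Its strained Z double bond is isomerised with catalytic iodine in daylight, and the route is rejoined at 18.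

Step 5. O-Triflation of the hindered 2,2,6-trisubstituted ketone may be slow and stop at partial conversion, while a stronger base would enolise the ester instead. The fallback sets out from 11. Soft enolisation with TMSOTf and Et3N in CH2Cl2 can only go towards the methyl-bearing carbon and should give methyl 2-[(1R)-2,2,4-trimethyl-3-(trimethylsilyloxy)cyclohex-3-en-1-yl]acetate F5. CsF and PhNTf2 in DME then release the enolate regiospecifically without an amide base and triflate it on oxygen. The route is rejoined at 12.

**Further compounds**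

F1 | step 3 | methyl (2E)-8-methyl-7-oxonon-2-enoate | CC(C)C(=O)CCC/C=C/C(=O)OC
F2 | step 3 | methyl 2-(2,2-dimethyl-3-oxocyclohexyl)acetate (racemate) | O=C1CCCC(CC(=O)OC)C1(C)C
F3 | step 9 | methyl (2E)-4-[(1R)-3-[(3E)-5-hydroxy-3-methylpent-3-en-1-yn-1-yl]-2,2,4-trimethylcyclohex-3-en-1-yl]-2-methylbut-2-enoate | OC/C=C(\C)C#CC1=C(C)CC[C@H](C/C=C(\C)C(=O)OC)C1(C)C
F4 | step 9 | methyl (2E)-4-[(1R)-3-[(1Z,3E)-5-hydroxy-3-methylpenta-1,3-dien-1-yl]-2,2,4-trimethylcyclohex-3-en-1-yl]-2-methylbut-2-enoate | OC/C=C(C)/C=C\C1=C(C)CC[C@H](C/C=C(\C)C(=O)OC)C1(C)C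
F5 | step 5 | methyl 2-[(1R)-2,2,4-trimethyl-3-(trimethylsilyloxy)cyclohex-3-en-1-yl]acetate | C[Si](C)(C)OC1=C(C)CC[C@H](CC(=O)OC)C1(C)C
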